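The route rests on cutting the C4'–C4a' bond of the lower pyran ring (O1', C2', C3', C4', C4a', C8a'), so that this ring is annulated last onto a phloroglucinol D-ring whose C8' already carries C4 of the robinetinidol unit. One Lewis-acid-triggered epoxy-arene cyclisation forms C4'–C4a', closes the ring and unmasks the C3' hydroxyl. It exploits C4a', the only free carbon ortho to O1' and activated by the C5' and C7' benzyloxy groups, so the 4→8 linkage is fixed by structure. The precursor is the fully benzylated D-ring aryl ether of (R)-aryl[(2R)-oxiranyl]methanol, which already holds the cis C2'/C3' stereocentres.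

Key step: step 8

Remark on the chemistry: 3,5-bis(benzyloxy)phenol, 3,4,5-tris(benzyloxy)benzaldehyde and 3,4,5-tris(benzyloxy)benzoic acid are taken as catalogue compounds. Primes denote the lower (epigallocatechin) unit.
Remark on the chemistry: the target is 2,3-trans-3,4-trans (2R,3S,4S) in the upper unit and 2',3'-cis (2'R,3'R) in the lower unit. The cyclisation precursor therefore needs the threo arrangement, R at the ether-bearing benzylic carbon and R at the oxirane carbon.

Step 1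
Reactants: 1 (+)-dihydrorobinetin
Product: 2 (2R,3R)-7-(benzyloxy)-3-hydroxy-2-[3,4,5-tris(benzyloxy)phenyl]chroman-4-one
Conditions: BnBr, K2CO3, DMF, rt, Ar
Reagents that add atoms: benzyl bromide BrCc1ccccc1
Why: Williamson etherification in which carbonate deprotonates only the four phenols, so the base-sensitive α-ketol and the (2R,3R) centres should be carried through unchanged.

Step 2
Reactants: 2 (2R,3R)-7-(benzyloxy)-3-hydroxy-2-[3,4,5-tris(benzyloxy)phenyl]chroman-4-one
Product: 3 (2R,3S,4R)-7-(benzyloxy)-2-[3,4,5-tris(benzyloxy)phenyl]chromane-3,4-diol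
Conditions: NaBH4, THF–MeOH, 0 °C
Reagents that add atoms: none
Why: Borohydride reduction of the aryl ketone, where axial hydride delivery should give mainly the equatorial 4-OH (3,4-trans, 4R); any C4 epimer is carried along because C4 is ionised in step 4.

Step 3
Reactants: 3 (2R,3S,4R)-7-(benzyloxy)-2-[3,4,5-tris(benzyloxy)phenyl]chromane-3,4-diol
Product: 4 (2R,3S,4R)-3,4,7-tris(benzyloxy)-2-[3,4,5-tris(benzyloxy)phenyl]chromane
Conditions: NaH, BnBr, Bu4NI (cat.), DMF, 0 °C → rt
Reagents that add atoms: benzyl bromide BrCc1ccccc1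
Why: Williamson etherification of both secondary alkoxides, done at the diol stage because the dihydroflavonol would not tolerate NaH; the C3 benzyl ether is the lasting protecting group and the C4 benzyl ether the benzylic leaving group, with no stereocentre touched.

Step 4
Reactants: 4 (2R,3S,4R)-3,4,7-tris(benzyloxy)-2-[3,4,5-tris(benzyloxy)phenyl]chromane; 5 3,5-bis(benzyloxy)phenol (excess)
Product: 6 3,5-bis(benzyloxy)-2-{(2R,3S,4S)-3,7-bis(benzyloxy)-2-[3,4,5-tris(benzyloxy)phenyl]chroman-4-yl}phenol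
Conditions: BF3·OEt2 (0.3 equiv), CH2Cl2, −40 → 0 °C
Reagents that add atoms: none
Why: Friedel–Crafts arylation of a flavan-4-yl cation (the 4-benzyloxy group, para to the 7-benzyloxy group, ionises), in which the phenol should react through the ring carbon ortho to its free hydroxyl (less hindered than the carbon between the two benzyloxy groups) and from the face anti to the C3 benzyloxy group, setting the new 4S (3,4-trans) centre.

Step 5
Reactants: 7 3,4,5-tris(benzyloxy)benzaldehyde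
Product: 8 (±)-1-[3,4,5-tris(benzyloxy)phenyl]prop-2-en-1-ol
Conditions: CH2=CHMgBr, THF, −78 → 0 °C
Reagents that add atoms: vinylmagnesium bromide C=C[Mg]Br
Why: Grignard 1,2-addition to an aryl aldehyde; the carbinol forms as the racemate and is resolved in step 6.

Step 6
Reactants: 8 (±)-1-[3,4,5-tris(benzyloxy)phenyl]prop-2-en-1-ol
Product: 9 (S)-[(2R)-oxiran-2-yl][3,4,5-tris(benzyloxy)phenyl]methanol
Conditions: Ti(OiPr)4 (cat.), L-(+)-DIPT (cat.), TBHP (0.5 equiv), 4 Å MS, CH2Cl2, −20 °C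
Reagents that add atoms: tert-butyl hydroperoxide CC(C)(C)OO
Why: Sharpless kinetic resolution (asymmetric epoxidation of a secondary allylic alcohol), in which the L-tartrate catalyst should epoxidise the (R)-carbinol much faster and on the face that gives the erythro (1S,2R) epoxy alcohol, the oxirane centre being set by the tartrate and the (S)-alcohol left behind when conversion is held near one half.

Step 7
Reactants: 6 3,5-bis(benzyloxy)-2-{(2R,3S,4S)-3,7-bis(benzyloxy)-2-[3,4,5-tris(benzyloxy)phenyl]chroman-4-yl}phenol; 9 (S)-[(2R)-oxiran-2-yl][3,4,5-tris(benzyloxy)phenyl]methanol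
Product: 10 (2R)-2-[(R)-{3,5-bis(benzyloxy)-2-[(2R,3S,4S)-3,7-bis(benzyloxy)-2-[3,4,5-tris(benzyloxy)phenyl]chroman-4-yl]phenoxy}[3,4,5-tris(benzyloxy)phenyl]methyl]oxirane
Conditions: PPh3, DIAD, toluene, 0 °C → rt
Reagents that add atoms: none
Why: Mitsunobu etherification, in which the phenol displaces the phosphonium-activated benzylic oxygen by SN2 and inverts the carbinol centre from S to R (erythro alcohol to threo ether), the neighbouring oxirane oxygen disfavouring ionisation and the oxirane itself staying a spectator.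

Step 8
Reactants: 10 (2R)-2-[(R)-{3,5-bis(benzyloxy)-2-[(2R,3S,4S)-3,7-bis(benzyloxy)-2-[3,4,5-tris(benzyloxy)phenyl]chroman-4-yl]phenoxy}[3,4,5-tris(benzyloxy)phenyl]methyl]oxirane
Product: 11 (2R,3R)-5,7-bis(benzyloxy)-8-{(2R,3S,4S)-3,7-bis(benzyloxy)-2-[3,4,5-tris(benzyloxy)phenyl]chroman-4-yl}-2-[3,4,5-tris(benzyloxy)phenyl]chroman-3-ol
Conditions: AuCl3 (5 mol %), AgOTf (15 mol %), ClCH2CH2Cl, 0 °C → rt
Reagents that add atoms: none
Why: The cationic gold(III) species coordinates the oxirane oxygen, and D-ring carbon C4a' (ortho to O1', ortho/para to the C5' and C7' benzyloxy groups) attacks the primary oxirane carbon in an SN2-like Friedel–Crafts alkylation, after which rearomatisation and proton transfer release the C3' hydroxyl. The closest known reaction type is the Lewis-acid-promoted cyclisation of aryl glycidyl ethers to chroman-3-ols. The ring O1'–C2'–C3'–C4'–C4a'–C8a' closes in the 6-endo mode; 5-exo attack on the internal oxirane carbon should be disfavoured because the short aryl ether tether cannot align C4a' with that C–O bond and because that carbon is the more hindered one. No stereocentre is created: C2' (R) and C3' (R) come from 10 and no bond to either is broken, so the 2',3'-cis relationship is retained. Regiochemistry on the D-ring is structural, since C8' already bears the upper unit and C6' cannot reach the oxirane. Chemoselectivity relies on a soft, catalytic Lewis acid at ambient temperature, under which the benzylic C2'–O1' ether (its cation destabilised by the adjacent oxirane oxygen) and the benzyl ethers should not ionise.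

Step 9
Reactants: 11 (2R,3R)-5,7-bis(benzyloxy)-8-{(2R,3S,4S)-3,7-bis(benzyloxy)-2-[3,4,5-tris(benzyloxy)phenyl]chroman-4-yl}-2-[3,4,5-tris(benzyloxy)phenyl]chroman-3-ol; 12 3,4,5-tris(benzyloxy)benzoic acid
Product: 13 (2R,3R)-5,7-bis(benzyloxy)-8-{(2R,3S,4S)-3,7-bis(benzyloxy)-2-[3,4,5-tris(benzyloxy)phenyl]chroman-4-yl}-2-[3,4,5-tris(benzyloxy)phenyl]chroman-3-yl 3,4,5-tris(benzyloxy)benzoate
Conditions: DCC, DMAP (cat.), CH2Cl2, rt
Reagents that add atoms: none
Why: Steglich esterification of the only free hydroxyl (the axial C3'–OH), with retention because the C3'–O bond is not broken.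

Step 10
Reactants: 13 (2R,3R)-5,7-bis(benzyloxy)-8-{(2R,3S,4S)-3,7-bis(benzyloxy)-2-[3,4,5-tris(benzyloxy)phenyl]chroman-4-yl}-2-[3,4,5-tris(benzyloxy)phenyl]chroman-3-yl 3,4,5-tris(benzyloxy)benzoate
Product: 14 robinetinidol-(4α→8)-epigallocatechin 3'-O-gallate (CNP0269431.1)
Conditions: H2 (1 atm), Pd(OH)2/C, THF–MeOH, rt
Reagents that add atoms: none
Why: Catalytic hydrogenolysis of all thirteen benzyl ethers under neutral conditions, which should leave the gallate ester, the pyran C–O bonds, the interflavan bond and every stereocentre untouched.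

Compound list
1 | (+)-dihydrorobinetin, (2R,3R)-3,7-dihydroxy-2-(3,4,5-trihydroxyphenyl)chroman-4-one | O=C1c2ccc(O)cc2O[C@H](c2cc(O)c(O)c(O)c2)[C@H]1O | starting material
2 | (2R,3R)-7-(benzyloxy)-3-hydroxy-2-[3,4,5-tris(benzyloxy)phenyl]chroman-4-one | O=C1c2ccc(OCc3ccccc3)cc2O[C@H](c2cc(OCc3ccccc3)c(OCc3ccccc3)c(OCc3ccccc3)c2)[C@H]1O | intermediate
3 | (2R,3S,4R)-7-(benzyloxy)-2-[3,4,5-tris(benzyloxy)phenyl]chromane-3,4-diol (major C4 epimer) | O[C@@H]1c2ccc(OCc3ccccc3)cc2O[C@H](c2cc(OCc3ccccc3)c(OCc3ccccc3)c(OCc3ccccc3)c2)[C@H]1O | intermediate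
4 | (2R,3S,4R)-3,4,7-tris(benzyloxy)-2-[3,4,5-tris(benzyloxy)phenyl]chromane | c1ccccc1CO[C@@H]1c2ccc(OCc3ccccc3)cc2O[C@H](c2cc(OCc3ccccc3)c(OCc3ccccc3)c(OCc3ccccc3)c2)[C@H]1OCc1ccccc1 | intermediate
5 | 3,5-bis(benzyloxy)phenol | Oc1cc(OCc2ccccc2)cc(OCc2ccccc2)c1 | starting material
6 | 3,5-bis(benzyloxy)-2-{(2R,3S,4S)-3,7-bis(benzyloxy)-2-[3,4,5-tris(benzyloxy)phenyl]chroman-4-yl}phenol | Oc1cc(OCc2ccccc2)cc(OCc2ccccc2)c1[C@@H]1c2ccc(OCc3ccccc3)cc2O[C@H](c2cc(OCc3ccccc3)c(OCc3ccccc3)c(OCc3ccccc3)c2)[C@H]1OCc1ccccc1 | intermediate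
7 | 3,4,5-tris(benzyloxy)benzaldehyde | O=Cc1cc(OCc2ccccc2)c(OCc2ccccc2)c(OCc2ccccc2)c1 | starting material
8 | (±)-1-[3,4,5-tris(benzyloxy)phenyl]prop-2-en-1-ol (racemate) | C=CC(O)c1cc(OCc2ccccc2)c(OCc2ccccc2)c(OCc2ccccc2)c1 | intermediate
9 | (S)-[(2R)-oxiran-2-yl][3,4,5-tris(benzyloxy)phenyl]methanol (erythro) | C1O[C@H]1[C@H](c1cc(OCc2ccccc2)c(OCc2ccccc2)c(OCc2ccccc2)c1)O | intermediate
10 | (2R)-2-[(R)-{3,5-bis(benzyloxy)-2-[(2R,3S,4S)-3,7-bis(benzyloxy)-2-[3,4,5-tris(benzyloxy)phenyl]chroman-4-yl]phenoxy}[3,4,5-tris(benzyloxy)phenyl]methyl]oxirane (key-step precursor) | C1O[C@H]1[C@@H](c1cc(OCc2ccccc2)c(OCc2ccccc2)c(OCc2ccccc2)c1)Oc1cc(OCc2ccccc2)cc(OCc2ccccc2)c1[C@@H]1c2ccc(OCc3ccccc3)cc2O[C@H](c2cc(OCc3ccccc3)c(OCc3ccccc3)c(OCc3ccccc3)c2)[C@H]1OCc1ccccc1 | intermediate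
11 | (2R,3R)-5,7-bis(benzyloxy)-8-{(2R,3S,4S)-3,7-bis(benzyloxy)-2-[3,4,5-tris(benzyloxy)phenyl]chroman-4-yl}-2-[3,4,5-tris(benzyloxy)phenyl]chroman-3-ol (benzylated robinetinidol-(4α→8)-epigallocatechin, free C3'–OH; key-step product) | O[C@@H]1Cc2c(OCc3ccccc3)cc(OCc3ccccc3)c([C@@H]3c4ccc(OCc5ccccc5)cc4O[C@H](c4cc(OCc5ccccc5)c(OCc5ccccc5)c(OCc5ccccc5)c4)[C@H]3OCc3ccccc3)c2O[C@@H]1c1cc(OCc2ccccc2)c(OCc2ccccc2)c(OCc2ccccc2)c1 | intermediate
12 | 3,4,5-tris(benzyloxy)benzoic acid | OC(=O)c1cc(OCc2ccccc2)c(OCc2ccccc2)c(OCc2ccccc2)c1 | starting material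
13 | 3'-O-[3,4,5-tris(benzyloxy)benzoyl] ester of 11 | O=C(O[C@@H]1Cc2c(OCc3ccccc3)cc(OCc3ccccc3)c([C@@H]3c4ccc(OCc5ccccc5)cc4O[C@H](c4cc(OCc5ccccc5)c(OCc5ccccc5)c(OCc5ccccc5)c4)[C@H]3OCc3ccccc3)c2O[C@@H]1c1cc(OCc2ccccc2)c(OCc2ccccc2)c(OCc2ccccc2)c1)c1cc(OCc2ccccc2)c(OCc2ccccc2)c(OCc2ccccc2)c1 | intermediate
14 | robinetinidol-(4α→8)-epigallocatechin 3'-O-gallate (CNP0269431.1) | O=C(O[C@@H]1Cc2c(O)cc(O)c([C@@H]3c4ccc(O)cc4O[C@H](c4cc(O)c(O)c(O)c4)[C@H]3O)c2O[C@@H]1c1cc(O)c(O)c(O)c1)c1cc(O)c(O)c(O)c1 | target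

Total step count: 10. Longest linear sequence: 8 steps (steps 1, 2, 3, 4, 7, 8, 9, 10).

Steps most likely to fail

Step 8 (key step). The cyclisation may be diverted by 5-exo attack on the internal oxirane carbon, by hydride-shift (Meinwald) rearrangement of the activated oxirane to a carbonyl compound, or by ionisation of the benzylic C2'–O1' ether. The fallback sets out from compound 4 and takes the lower pyran ring ready-made instead of closing it. Commercial (−)-epigallocatechin is benzylated on its five phenols (BnBr, K2CO3, DMF) to 5,7,3',4',5'-penta-O-benzyl-(−)-epigallocatechin F1. F1, used in excess, is then coupled with 4 (TMSOTf or BF3·OEt2, CH2Cl2, −78 °C), the C4 cation being captured by C8 of F1 anti to the C3 benzyloxy group. This conventional interflavan Friedel–Crafts coupling comes back to the route at compound 11, at the price of having to control C8 versus C6 attack.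

Step 7. The hindered, weakly acidic phenol may capture the activated carbinol too slowly, so that alkylation of the reduced azodicarboxylate or partial ionisation at the benzylic carbon (loss of clean inversion) takes over. The fallback sets out from compounds 7 and 6 and replaces the redox condensation by an epoxide opening. A Z-selective Horner–Wadsworth–Emmons olefination of 7 (ethyl 2-(diphenoxyphosphoryl)acetate, NaH, THF, −78 °C) should give ethyl (Z)-3-[3,4,5-tris(benzyloxy)phenyl]prop-2-enoate F2. DIBAL-H (CH2Cl2, −78 °C) reduces it to (Z)-3-[3,4,5-tris(benzyloxy)phenyl]prop-2-en-1-ol F3. Sharpless epoxidation with D-(−)-DIPT gives the cis epoxy alcohol [(2R,3S)-3-[3,4,5-tris(benzyloxy)phenyl]oxiran-2-yl]methanol F4. The caesium phenoxide of 6 (Cs2CO3, DMF, 60 °C) should open F4 at the benzylic carbon with inversion to the threo diol (2R,3R)-3-aryloxy-3-[3,4,5-tris(benzyloxy)phenyl]propane-1,2-diol F5, the aryloxy group being that of 6. Selective primary tosylation (TsCl, Et3N, Bu2SnO cat.) gives the (2R,3R) primary monotosylate F6, and K2CO3 in MeOH closes the terminal oxirane with retention at the carbinol carbon, coming back to the route at compound 10.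

Step 4. The phenol may react through the carbon para to its hydroxyl (between the two benzyloxy groups), or the first adduct may be alkylated a second time. The fallback sets out from compound 4 and uses a nucleophile whose three ring carbons are equivalent. Condensation of 4 with a large excess of commercial phloroglucinol (BF3·OEt2, dioxane–CH2Cl2, 0 °C) can give only one C-aryl constitution, 2-{(2R,3S,4S)-3,7-bis(benzyloxy)-2-[3,4,5-tris(benzyloxy)phenyl]chroman-4-yl}benzene-1,3,5-triol F7. Two equivalents of BnBr with K2CO3 in DMF should then benzylate the unhindered para hydroxyl and one of the two equivalent ortho hydroxyls. After chromatographic removal of under- and over-benzylated material this comes back to the route at compound 6.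

Further compounds
F1 | step 8 | 5,7,3',4',5'-penta-O-benzyl-(−)-epigallocatechin | O[C@@H]1Cc2c(OCc3ccccc3)cc(OCc3ccccc3)cc2O[C@@H]1c1cc(OCc2ccccc2)c(OCc2ccccc2)c(OCc2ccccc2)c1
F2 | step 7 | ethyl (Z)-3-[3,4,5-tris(benzyloxy)phenyl]prop-2-enoate | CCOC(=O)/C=C\c1cc(OCc2ccccc2)c(OCc2ccccc2)c(OCc2ccccc2)c1
F3 | step 7 | (Z)-3-[3,4,5-tris(benzyloxy)phenyl]prop-2-en-1-ol | OC/C=C\c1cc(OCc2ccccc2)c(OCc2ccccc2)c(OCc2ccccc2)c1
F4 | step 7 | [(2R,3S)-3-[3,4,5-tris(benzyloxy)phenyl]oxiran-2-yl]methanol | OC[C@H]1O[C@H]1c1cc(OCc2ccccc2)c(OCc2ccccc2)c(OCc2ccccc2)c1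
F5 | step 7 | (2R,3R)-3-{3,5-bis(benzyloxy)-2-[(2R,3S,4S)-3,7-bis(benzyloxy)-2-[3,4,5-tris(benzyloxy)phenyl]chroman-4-yl]phenoxy}-3-[3,4,5-tris(benzyloxy)phenyl]propane-1,2-diol | OC[C@@H](O)[C@@H](c1cc(OCc2ccccc2)c(OCc2ccccc2)c(OCc2ccccc2)c1)Oc1cc(OCc2ccccc2)cc(OCc2ccccc2)c1[C@@H]1c2ccc(OCc3ccccc3)cc2O[C@H](c2cc(OCc3ccccc3)c(OCc3ccccc3)c(OCc3ccccc3)c2)[C@H]1OCc1ccccc1
F6 | step 7 | (2R,3R)-3-{3,5-bis(benzyloxy)-2-[(2R,3S,4S)-3,7-bis(benzyloxy)-2-[3,4,5-tris(benzyloxy)phenyl]chroman-4-yl]phenoxy}-2-hydroxy-3-[3,4,5-tris(benzyloxy)phenyl]propyl 4-methylbenzenesulfonate | Cc1ccc(cc1)S(=O)(=O)OC[C@@H](O)[C@@H](c1cc(OCc2ccccc2)c(OCc2ccccc2)c(OCc2ccccc2)c1)Oc1cc(OCc2ccccc2)cc(OCc2ccccc2)c1[C@@H]1c2ccc(OCc3ccccc3)cc2O[C@H](c2cc(OCc3ccccc3)c(OCc3ccccc3)c(OCc3ccccc3)c2)[C@H]1OCc1ccccc1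
F7 | step 4 | 2-{(2R,3S,4S)-3,7-bis(benzyloxy)-2-[3,4,5-tris(benzyloxy)phenyl]chroman-4-yl}benzene-1,3,5-triol | Oc1cc(O)c([C@@H]2c3ccc(OCc4ccccc4)cc3O[C@H](c3cc(OCc4ccccc4)c(OCc4ccccc4)c(OCc4ccccc4)c3)[C@H]2OCc2ccccc2)c(O)c1
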